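The readings were computed on assumed constants, noise included.

0.100 M of nucleophile stands over in alpha if I count the main step by itself, one nucleophile per electrophile. I build the flask up from that number.

| flask | electrophile | nucleophile | protic impurity | remark | time |
|---|---|---|---|---|---|
| south-west | 0.050 M | 0.20 M | 1 mM | run made earlier |  |
| south-east | 0.050 M | 0.48 M | 1 mM | run made earlier |  |
| alpha | 0.050 M | 0.150 M | 1.00 mM |  | 8.0 min |
| theta | 0.050 M | 0.220 M | 1.00 mM |  | 8.0 min |
| delta | 0.050 M | 0.340 M | 1.00 mM |  | 8.0 min |

| run | time / min | electrophile / % | product / % |
|---|---|---|---|
| south-west | 0.333 | 48.0 | 53.8 |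
| south-west | 0.667 | 26.6 | 74.7 |
| south-west | 1.00 | 15.2 | 85.3 |
| south-west | 2.00 | 3.7 | 94.8 |
| south-west | 4.00 | 1.3 | 100.2 |
| south-east | 0.333 | 14.8 | 83.7 |
| south-east | 1.00 | 0.8 | 100.5 |
| south-east | 2.00 | 0.5 | 99.8 |
| south-east | 3.00 | 0.5 | 99.4 |
| south-east | 4.00 | 0 | 98.7 |

(scatter of a reading: 1 percentage point)

1. part of the electrophile that has reacted at the end, alpha
2. part of the electrophile that has reacted at the end, theta
3. part of the electrophile that has reacted at the end, delta
4. what raising the concentration of nucleophile from its lowest to its highest value here does to the part of the electrophile that has reacted (changes below 5 percentage points count as none) (it rises / no change / it falls)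

- the earlier runs were read with a standard deviation of 1 percentage point
- steps under discussion: electrophile + nucleophile -> acid set free + product; nucleophile + acid set free <-> protonated nucleophile; nucleophile + protic impurity -> quenched reagent

Next comes the acid set free. It pairs with a nucleophile, so each electrophile costs a second one, and the number falls to 0.0500 M. Then the protic impurity takes 0.001 M, which leaves 0.0490 M. I call this the spare nucleophile: the nucleophile charged, minus twice the electrophile, minus the impurity. Its zero is the balanced charge. Above zero the electrophile is the limiting reagent; below zero the nucleophile is.

The spare also gives me a clock. Late in a run the free nucleophile is close to the spare, so the electrophile decays pseudo-first-order, with a time constant inverse to the spare. Between 1.00 min and 2.00 min the south-west readings, with a spare of 0.0990 M, give 0.708 min. Scaled to alpha, that is 1.43 min, so 8.0 min holds 5.59 time constants. A plain exponential from the full charge then gives 99.6% reacted in alpha. Theta and delta have spares of 0.119 M and 0.239 M, so their clocks run faster, and I expect no change across the range.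

The forecast says 99.8%, 100% and 100% for alpha, theta and delta, and no change. Its ground is that “two nucleophile are used per electrophile”. For alpha my own figure is 99.6%, the forecast's 99.8%.

The flasks give 99.8%, >99.9% and 100%, and no change, with a change of 0.17 percentage points.

    electrophile + nucleophile → acid set free + product (k = 0.225 L mol⁻¹ s⁻¹)
    nucleophile + acid set free ⇌ protonated nucleophile, settled at all times (K = 36000 L mol⁻¹)
    nucleophile + protic impurity → quenched reagent (k = 40.7 L mol⁻¹ s⁻¹)

Alpha is nearly at rest at 8.0 min: 0.17% of its electrophile is left, and at 80.0 min the part reacted is 100%, a gain of 0.20 points. Its free nucleophile stays at 32.7% of the charge, which is 0.0492 M, close to the spare of 0.0490 M. Now take alpha with 0.085 M of electrophile. The spare there is −0.0210 M, below zero, so the nucleophile is the limiting reagent and 12.4% of the electrophile should stay. That flask gives 13% left and 86.6% reacted, with 1.7% of its nucleophile free.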